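**Strategy.** The route rests on cutting ring B of the decalin (naphthalene locants, C1 carrying the acid chain: C1–C4, C4a, C8a) across the C2–C3 and C1–C8a bonds. Both are made in one intramolecular Diels–Alder reaction of a monocyclic 1-vinylcyclohexene (ring C, with the C5 quaternary and C6 centres already set) whose phenol is esterified as a 4,4-dimethylallenoate. The α,β-bond of the allene adds across the diene, so the untouched allene bond becomes the C2 isopropylidene, the tetrasubstituted diene terminus becomes the C8a methyl-bearing quaternary carbon, and the temporary nine-membered aryl lactone, built on the phenol ortho to the C5 benzylic arm, dictates the diene face. Lactone opening, C4=C4a reduction, C1 epimerisation and two-carbon homologation then give the acid.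

Key step: step 12

Remark: locants C1–C8a are those of the decahydronaphthalene core of the target (C1 propanoic acid chain, C2 isopropylidene, C4a ring-fusion CH, C5 methyl and arylmethyl, C6 methyl, C8a angular methyl); α is the face of the C5 arylmethyl group, β the face of the C5 and C8a methyl groups; compounds 6, 17 and 18 are taken as commercial.

Step 1
Reactants: 1 4-methoxy-2-methylphenol
Product: 2 2-hydroxy-5-methoxy-3-methylbenzaldehyde
Conditions: (CH2O)n, MgCl2, Et3N, MeCN, reflux; aq. HCl
Reagents that add atoms: paraformaldehyde (formaldehyde), C=O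
Why: Magnesium phenoxide-directed ortho-formylation; only one ortho position is free, and a second formaldehyde equivalent acts as hydride acceptor.

Step 2
Reactants: 2 2-hydroxy-5-methoxy-3-methylbenzaldehyde
Product: 3 2-(tert-butyldimethylsilyloxy)-5-methoxy-3-methylbenzaldehyde
Conditions: TBSCl, imidazole, DMF, 25 °C
Reagents that add atoms: tert-butyldimethylsilyl chloride, CC(C)(C)[Si](C)(C)Cl
Why: Silyl ether formation; the group must survive organometallic and strong-base steps and be removable by fluoride without acid.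

Step 3
Reactants: 3 2-(tert-butyldimethylsilyloxy)-5-methoxy-3-methylbenzaldehyde
Product: 4 [2-(tert-butyldimethylsilyloxy)-5-methoxy-3-methylphenyl]methanol
Conditions: NaBH4, MeOH, 0 °C
Reagents that add atoms: none
Why: Borohydride reduction of the aldehyde; nothing else in the molecule is reducible.

Step 4
Reactants: 4 [2-(tert-butyldimethylsilyloxy)-5-methoxy-3-methylphenyl]methanol
Product: 5 [2-(bromomethyl)-4-methoxy-6-methylphenoxy](tert-butyl)dimethylsilane
Conditions: CBr4, PPh3, CH2Cl2, 0 °C
Reagents that add atoms: carbon tetrabromide, BrC(Br)(Br)Br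
Why: Appel reaction under neutral conditions, so the aryl silyl ether is kept.

Step 5
Reactants: 5 [2-(bromomethyl)-4-methoxy-6-methylphenoxy](tert-butyl)dimethylsilane, 6 2-iodocyclohex-2-en-1-one
Product: 8 2-{[2-(tert-butyldimethylsilyloxy)-5-methoxy-3-methylphenyl]methyl}cyclohex-2-en-1-one, via arylmethylzinc bromide 7 (not isolated)
Conditions: Zn dust, LiCl, THF, 25 °C; then 6, Pd(OAc)2 (2 mol %), SPhos (4 mol %), 25 °C
Reagents that add atoms: none
Why: LiCl-assisted zinc insertion into the benzylic bromide, then Negishi coupling with the α-iodoenone; the benzylic partner has no β-hydrogen.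

Step 6
Reactants: 8 2-{[2-(tert-butyldimethylsilyloxy)-5-methoxy-3-methylphenyl]methyl}cyclohex-2-en-1-one
Product: 10 (2S,3S)-2-{[2-(tert-butyldimethylsilyloxy)-5-methoxy-3-methylphenyl]methyl}-2,3-dimethylcyclohexan-1-one, via bromomagnesium enolate 9 (not isolated)
Conditions: MeMgBr, Cu(OTf)2 (3 mol %), chiral imidazolinium salt (N-heterocyclic carbene precursor, 4 mol %), Et2O, −30 °C; then MeI, DMPU, −30 → 0 °C
Reagents that add atoms: methylmagnesium bromide, C[Mg]Br; iodomethane, CI
Why: Copper-catalysed enantioselective conjugate addition to an α-substituted cyclohexenone (ligand enantiomer chosen for 3S), then enolate alkylation anti to the new C3 methyl; this should give the trans-2,3-dimethyl array with the arylmethyl group cis to the C3 methyl.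

Step 7
Reactants: 10 (2S,3S)-2-{[2-(tert-butyldimethylsilyloxy)-5-methoxy-3-methylphenyl]methyl}-2,3-dimethylcyclohexan-1-one
Product: 12 (2S,3S)-2-{[2-(tert-butyldimethylsilyloxy)-5-methoxy-3-methylphenyl]methyl}-2,3,6-trimethylcyclohexan-1-one (both C6 epimers), via lithium enolate 11 (not isolated)
Conditions: LDA, THF, −78 °C; then MeI, −78 → 0 °C
Reagents that add atoms: iodomethane, CI
Why: Enolate alkylation; only C6 can be enolised because C2 is quaternary, and the C6 epimers converge in step 8.

Step 8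
Reactants: 12 (2S,3S)-2-{[2-(tert-butyldimethylsilyloxy)-5-methoxy-3-methylphenyl]methyl}-2,3,6-trimethylcyclohexan-1-one
Product: 14 (5S,6S)-6-{[2-(tert-butyldimethylsilyloxy)-5-methoxy-3-methylphenyl]methyl}-2,5,6-trimethylcyclohex-1-en-1-yl trifluoromethanesulfonate, via potassium enolate 13 (not isolated)
Conditions: KHMDS, THF, −78 → 0 °C; then PhNTf2, 0 → 25 °C
Reagents that add atoms: N-phenylbis(trifluoromethanesulfonimide), O=S(=O)(N(c1ccccc1)S(=O)(=O)C(F)(F)F)C(F)(F)F
Why: Enolate O-triflation; removal of the single remaining α-hydrogen gives the tetrasubstituted enol triflate regiospecifically.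

Step 9
Reactants: 14 (5S,6S)-6-{[2-(tert-butyldimethylsilyloxy)-5-methoxy-3-methylphenyl]methyl}-2,5,6-trimethylcyclohex-1-en-1-yl trifluoromethanesulfonate
Product: 15 tert-butyl(2-{[(1S,6S)-2-ethenyl-1,3,6-trimethylcyclohex-2-en-1-yl]methyl}-4-methoxy-6-methylphenoxy)dimethylsilane
Conditions: CH2=CHSnBu3, Pd(PPh3)4 (5 mol %), LiCl, THF, 65 °C
Reagents that add atoms: tributyl(vinyl)stannane, C=C[Sn](CCCC)(CCCC)CCCC
Why: Stille coupling of the hindered enol triflate (LiCl assists transmetalation), as for 2,6,6-trimethylcyclohexenyl triflate, gives the 1-vinylcyclohexene diene.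

Step 10
Reactants: 15 tert-butyl(2-{[(1S,6S)-2-ethenyl-1,3,6-trimethylcyclohex-2-en-1-yl]methyl}-4-methoxy-6-methylphenoxy)dimethylsilane
Product: 16 2-{[(1S,6S)-2-ethenyl-1,3,6-trimethylcyclohex-2-en-1-yl]methyl}-4-methoxy-6-methylphenol
Conditions: TBAF, THF, 0 °C; aq. NH4Cl
Reagents that add atoms: none
Why: Fluoride cleavage of the aryl silyl ether; no acid touches the electron-rich diene.

Step 11
Reactants: 16 2-{[(1S,6S)-2-ethenyl-1,3,6-trimethylcyclohex-2-en-1-yl]methyl}-4-methoxy-6-methylphenol, 17 (triphenylphosphoranylidene)ketene, 18 2-methylpropanoyl chloride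
Product: 21 2-{[(1S,6S)-2-ethenyl-1,3,6-trimethylcyclohex-2-en-1-yl]methyl}-4-methoxy-6-methylphenyl 4-methylpenta-2,3-dienoate, via aryl ylide ester 19 (not isolated), via dimethylketene 20 (not isolated)
Conditions: 17, THF, 50 °C; then 18, Et3N, 0 → 25 °C
Reagents that add atoms: none
Why: The phenol adds across the cumulated ylide to give an ester-stabilised ylide, whose Wittig reaction with dimethylketene (from the acid chloride and Et3N) forms the allenoate without handling the free allenic acid.

Step 12
Reactants: 21 2-{[(1S,6S)-2-ethenyl-1,3,6-trimethylcyclohex-2-en-1-yl]methyl}-4-methoxy-6-methylphenyl 4-methylpenta-2,3-dienoate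
Product: 22 bridged nine-membered aryl lactone of (1S,5S,6S,8aS)-5-[(2-hydroxy-5-methoxy-3-methylphenyl)methyl]-5,6,8a-trimethyl-2-(propan-2-ylidene)-1,2,3,5,6,7,8,8a-octahydronaphthalene-1-carboxylic acid (C1 carboxyl esterified with the phenolic oxygen)
Conditions: toluene (0.005 M), BHT (cat.), 110 °C
Reagents that add atoms: none
Why: Thermal, concerted but asynchronous [4+2] cycloaddition in which the ester-conjugated α,β-bond of the allenoate adds across the 1-vinylcyclohexene diene, C2–C3 forming ahead of the congested C1–C8a bond; the remote allene π-bond is not involved and is left as the C2 isopropylidene. The closest known reaction types are the type 2 intramolecular Diels–Alder reaction (tether on an internal diene carbon), Diels–Alder reactions of 4,4-disubstituted allenoates and those of 2,6,6-trimethyl-1-vinylcyclohexene. Ring B is closed by the [4+2] bond pair, and the nine-membered lactone is closed by the same C1–C8a bond as the bridging ring of a bicyclo[6.3.1] system whose C4=C4a bridgehead alkene is unstrained. C8a is controlled by the tether: the dienophile hangs from the α-oriented arylmethyl group on C5 and can reach only the α face of the diene, which places the C8a methyl β, syn to the C5 methyl; C1 is controlled by the same ring, which holds the carbonyl on the α face (H β). Regioselectivity (ester-bearing carbon to the tetrasubstituted terminus, central allene carbon to the vinyl CH2) is secured both by the tether geometry and by the matching polarity of the alkyl-substituted diene and the allenoate. High dilution and the lowest workable temperature are needed to keep oligomerisation, [1,5]-hydrogen shift of the diene and the reversible arene–allene cycloaddition (disfavoured by the ortho,ortho-disubstituted aryl ring) in check.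

Step 13
Reactants: 22 bridged nine-membered aryl lactone
Product: 23 methyl (1S,5S,6S,8aS)-5-[(2-hydroxy-5-methoxy-3-methylphenyl)methyl]-5,6,8a-trimethyl-2-(propan-2-ylidene)-1,2,3,5,6,7,8,8a-octahydronaphthalene-1-carboxylate
Conditions: K2CO3 (0.2 equiv), MeOH, 25 °C
Reagents that add atoms: methanol, CO
Why: Base-catalysed transesterification of the aryl ester (phenoxide leaving group) opens the temporary ring; C1 keeps the α (axial) ester, which also avoids allylic 1,3-strain with the isopropylidene.

Step 14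
Reactants: 23 methyl (1S,5S,6S,8aS)-5-[(2-hydroxy-5-methoxy-3-methylphenyl)methyl]-5,6,8a-trimethyl-2-(propan-2-ylidene)-1,2,3,5,6,7,8,8a-octahydronaphthalene-1-carboxylate
Product: 24 methyl (1R,4aR,5S,6S,8aR)-5-[(2-hydroxy-5-methoxy-3-methylphenyl)methyl]-5,6,8a-trimethyl-2-(propan-2-ylidene)decahydronaphthalene-1-carboxylate
Conditions: Mn(dpm)3 (10 mol %; dpm = 2,2,6,6-tetramethylheptane-3,5-dionate), PhSiH3, t-BuOOH, i-PrOH, 22 °C
Reagents that add atoms: none
Why: Metal-hydride hydrogen-atom-transfer hydrogenation; transfer to C4, the only alkene carbon bearing hydrogen, should beat transfer to the fully substituted isopropylidene carbons, and the tertiary C4a radical should take its hydrogen on the α face (phenolic O–H of the C5 arm as internal donor, C5 and C8a methyls blocking the β face), giving the trans ring fusion.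

Step 15
Reactants: 24 methyl (1R,4aR,5S,6S,8aR)-5-[(2-hydroxy-5-methoxy-3-methylphenyl)methyl]-5,6,8a-trimethyl-2-(propan-2-ylidene)decahydronaphthalene-1-carboxylate
Product: 26 methyl (1S,4aR,5S,6S,8aR)-5-[(2-hydroxy-5-methoxy-3-methylphenyl)methyl]-5,6,8a-trimethyl-2-(propan-2-ylidene)decahydronaphthalene-1-carboxylate, via dilithium enolate 25 (not isolated)
Conditions: LDA (2.5 equiv), THF, −78 → −40 °C; then t-BuCO2H, −78 °C
Reagents that add atoms: none
Why: Kinetic (deconjugative) protonation of the extended ester enolate at C1 on the α face, anti to the axial C8a methyl, should give the less stable equatorial 1β ester required by the target.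

Step 16
Reactants: 26 methyl (1S,4aR,5S,6S,8aR)-5-[(2-hydroxy-5-methoxy-3-methylphenyl)methyl]-5,6,8a-trimethyl-2-(propan-2-ylidene)decahydronaphthalene-1-carboxylate
Product: 28 methyl (2E)-3-[(1S,4aR,5S,6S,8aR)-5-[(2-hydroxy-5-methoxy-3-methylphenyl)methyl]-5,6,8a-trimethyl-2-(propan-2-ylidene)decahydronaphthalen-1-yl]prop-2-enoate, via aldehyde 27 (not isolated)
Conditions: DIBAL-H (3 equiv), CH2Cl2, −78 °C; then MeOH, Ph3P=CHCO2Me, −78 → 25 °C
Reagents that add atoms: methyl (triphenylphosphoranylidene)acetate, COC(=O)C=P(c1ccccc1)(c1ccccc1)c1ccccc1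
Why: Low-temperature DIBAL-H reduction stops at the aluminium hemiacetal; in situ Wittig reaction with a stabilised, weakly basic ylide gives the (E)-enoate without isolating the epimerisable β,γ-unsaturated aldehyde.

Step 17
Reactants: 28 methyl (2E)-3-[(1S,4aR,5S,6S,8aR)-5-[(2-hydroxy-5-methoxy-3-methylphenyl)methyl]-5,6,8a-trimethyl-2-(propan-2-ylidene)decahydronaphthalen-1-yl]prop-2-enoate
Product: 30 3-[(1S,4aR,5S,6S,8aR)-5-[(2-hydroxy-5-methoxy-3-methylphenyl)methyl]-5,6,8a-trimethyl-2-(propan-2-ylidene)decahydronaphthalen-1-yl]propanoic acid, via methyl ester 29 (not isolated)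
Conditions: Mg, MeOH, 25 °C; then LiOH, THF/H2O, 50 °C; aq. HCl
Reagents that add atoms: lithium hydroxide, [Li+].[OH-]
Why: Dissolving-metal conjugate reduction (Mg/MeOH) touches only the enoate C=C and leaves the isolated tetrasubstituted alkene; saponification then frees the acid.

**Compound list**

1 | 4-methoxy-2-methylphenol | COc1ccc(O)c(C)c1 | starting material
2 | 2-hydroxy-5-methoxy-3-methylbenzaldehyde | COc1cc(C)c(O)c(C=O)c1 | intermediate
3 | 2-(tert-butyldimethylsilyloxy)-5-methoxy-3-methylbenzaldehyde | COc1cc(C)c(O[Si](C)(C)C(C)(C)C)c(C=O)c1 | intermediate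
4 | [2-(tert-butyldimethylsilyloxy)-5-methoxy-3-methylphenyl]methanol | COc1cc(C)c(O[Si](C)(C)C(C)(C)C)c(CO)c1 | intermediate
5 | [2-(bromomethyl)-4-methoxy-6-methylphenoxy](tert-butyl)dimethylsilane | COc1cc(C)c(O[Si](C)(C)C(C)(C)C)c(CBr)c1 | intermediate
6 | 2-iodocyclohex-2-en-1-one | O=C1CCCC=C1I | starting material
7 | [2-(tert-butyldimethylsilyloxy)-5-methoxy-3-methylphenyl]methylzinc bromide | COc1cc(C)c(O[Si](C)(C)C(C)(C)C)c(C[Zn]Br)c1 | intermediate
8 | 2-{[2-(tert-butyldimethylsilyloxy)-5-methoxy-3-methylphenyl]methyl}cyclohex-2-en-1-one | COc1cc(C)c(O[Si](C)(C)C(C)(C)C)c(CC2=CCCCC2=O)c1 | intermediate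
9 | bromomagnesium C1=C2 enolate of (3S)-2-{[2-(tert-butyldimethylsilyloxy)-5-methoxy-3-methylphenyl]methyl}-3-methylcyclohexan-1-one | COc1cc(C)c(O[Si](C)(C)C(C)(C)C)c(CC2=C(O[Mg]Br)CCC[C@@H]2C)c1 | intermediate
10 | (2S,3S)-2-{[2-(tert-butyldimethylsilyloxy)-5-methoxy-3-methylphenyl]methyl}-2,3-dimethylcyclohexan-1-one (2-methyl trans to 3-methyl) | COc1cc(C)c(O[Si](C)(C)C(C)(C)C)c(C[C@]2(C)C(=O)CCC[C@@H]2C)c1 | intermediate
11 | lithium C1=C6 enolate of 10 | COc1cc(C)c(O[Si](C)(C)C(C)(C)C)c(C[C@]2(C)C(O[Li])=CCC[C@@H]2C)c1 | intermediate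
12 | (2S,3S)-2-{[2-(tert-butyldimethylsilyloxy)-5-methoxy-3-methylphenyl]methyl}-2,3,6-trimethylcyclohexan-1-one (C6 epimers) | COc1cc(C)c(O[Si](C)(C)C(C)(C)C)c(C[C@]2(C)C(=O)C(C)CC[C@@H]2C)c1 | intermediate
13 | potassium C1=C6 enolate of 12 | COc1cc(C)c(O[Si](C)(C)C(C)(C)C)c(C[C@]2(C)C(O[K])=C(C)CC[C@@H]2C)c1 | intermediate
14 | (5S,6S)-6-{[2-(tert-butyldimethylsilyloxy)-5-methoxy-3-methylphenyl]methyl}-2,5,6-trimethylcyclohex-1-en-1-yl trifluoromethanesulfonate | COc1cc(C)c(O[Si](C)(C)C(C)(C)C)c(C[C@]2(C)C(OS(=O)(=O)C(F)(F)F)=C(C)CC[C@@H]2C)c1 | intermediate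
15 | tert-butyl(2-{[(1S,6S)-2-ethenyl-1,3,6-trimethylcyclohex-2-en-1-yl]methyl}-4-methoxy-6-methylphenoxy)dimethylsilane | COc1cc(C)c(O[Si](C)(C)C(C)(C)C)c(C[C@]2(C)C(C=C)=C(C)CC[C@@H]2C)c1 | intermediate
16 | 2-{[(1S,6S)-2-ethenyl-1,3,6-trimethylcyclohex-2-en-1-yl]methyl}-4-methoxy-6-methylphenol | COc1cc(C)c(O)c(C[C@]2(C)C(C=C)=C(C)CC[C@@H]2C)c1 | intermediate
17 | (triphenylphosphoranylidene)ketene | O=C=C=P(c1ccccc1)(c1ccccc1)c1ccccc1 | starting material
18 | 2-methylpropanoyl chloride | CC(C)C(Cl)=O | starting material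
19 | 2-{[(1S,6S)-2-ethenyl-1,3,6-trimethylcyclohex-2-en-1-yl]methyl}-4-methoxy-6-methylphenyl (triphenylphosphoranylidene)acetate | COc1cc(C)c(OC(=O)C=P(c3ccccc3)(c3ccccc3)c3ccccc3)c(C[C@]2(C)C(C=C)=C(C)CC[C@@H]2C)c1 | intermediate
20 | dimethylketene | CC(C)=C=O | intermediate
21 | 2-{[(1S,6S)-2-ethenyl-1,3,6-trimethylcyclohex-2-en-1-yl]methyl}-4-methoxy-6-methylphenyl 4-methylpenta-2,3-dienoate | COc1cc(C)c(OC(=O)C=C=C(C)C)c(C[C@]2(C)C(C=C)=C(C)CC[C@@H]2C)c1 | intermediate
22 | bridged nine-membered aryl lactone: (1S,5S,6S,8aS)-5,6,8a-trimethyl-2-(propan-2-ylidene)-1,2,3,5,6,7,8,8a-octahydronaphthalene-1-carboxylate esterified with the phenol oxygen of its own C5 (2-hydroxy-5-methoxy-3-methylphenyl)methyl group; C1 carbonyl and C5 arylmethyl α, C5 and C8a methyls β, C6 methyl α | COc1cc(C)c(O5)c(C[C@]2(C)C3=CCC(=C(C)C)[C@H](C5=O)[C@]3(C)CC[C@@H]2C)c1 | intermediate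
23 | methyl (1S,5S,6S,8aS)-5-[(2-hydroxy-5-methoxy-3-methylphenyl)methyl]-5,6,8a-trimethyl-2-(propan-2-ylidene)-1,2,3,5,6,7,8,8a-octahydronaphthalene-1-carboxylate (ester α) | COc1cc(C)c(O)c(C[C@]2(C)C3=CCC(=C(C)C)[C@H](C(=O)OC)[C@]3(C)CC[C@@H]2C)c1 | intermediate
24 | methyl (1R,4aR,5S,6S,8aR)-5-[(2-hydroxy-5-methoxy-3-methylphenyl)methyl]-5,6,8a-trimethyl-2-(propan-2-ylidene)decahydronaphthalene-1-carboxylate (trans-fused, ester α) | COc1cc(C)c(O)c(C[C@]2(C)[C@H]3CCC(=C(C)C)[C@H](C(=O)OC)[C@]3(C)CC[C@@H]2C)c1 | intermediate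
25 | dilithium salt of 24 (lithium phenoxide and lithium ester enolate at C1) | COc1cc(C)c(O[Li])c(C[C@]2(C)[C@H]3CCC(=C(C)C)C(=C(OC)O[Li])[C@]3(C)CC[C@@H]2C)c1 | intermediate
26 | methyl (1S,4aR,5S,6S,8aR)-5-[(2-hydroxy-5-methoxy-3-methylphenyl)methyl]-5,6,8a-trimethyl-2-(propan-2-ylidene)decahydronaphthalene-1-carboxylate (ester β) | COc1cc(C)c(O)c(C[C@]2(C)[C@H]3CCC(=C(C)C)[C@@H](C(=O)OC)[C@]3(C)CC[C@@H]2C)c1 | intermediate
27 | (1S,4aR,5S,6S,8aR)-5-[(2-hydroxy-5-methoxy-3-methylphenyl)methyl]-5,6,8a-trimethyl-2-(propan-2-ylidene)decahydronaphthalene-1-carbaldehyde | COc1cc(C)c(O)c(C[C@]2(C)[C@H]3CCC(=C(C)C)[C@@H](C=O)[C@]3(C)CC[C@@H]2C)c1 | intermediate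
28 | methyl (2E)-3-[(1S,4aR,5S,6S,8aR)-5-[(2-hydroxy-5-methoxy-3-methylphenyl)methyl]-5,6,8a-trimethyl-2-(propan-2-ylidene)decahydronaphthalen-1-yl]prop-2-enoate | COc1cc(C)c(O)c(C[C@]2(C)[C@H]3CCC(=C(C)C)[C@@H](/C=C/C(=O)OC)[C@]3(C)CC[C@@H]2C)c1 | intermediate
29 | methyl 3-[(1S,4aR,5S,6S,8aR)-5-[(2-hydroxy-5-methoxy-3-methylphenyl)methyl]-5,6,8a-trimethyl-2-(propan-2-ylidene)decahydronaphthalen-1-yl]propanoate | COc1cc(C)c(O)c(C[C@]2(C)[C@H]3CCC(=C(C)C)[C@@H](CCC(=O)OC)[C@]3(C)CC[C@@H]2C)c1 | intermediate
30 | 3-[(1S,4aR,5S,6S,8aR)-5-[(2-hydroxy-5-methoxy-3-methylphenyl)methyl]-5,6,8a-trimethyl-2-(propan-2-ylidene)decahydronaphthalen-1-yl]propanoic acid | COc1cc(C)c(O)c(C[C@]2(C)[C@H]3CCC(=C(C)C)[C@@H](CCC(=O)O)[C@]3(C)CC[C@@H]2C)c1 | target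

**Step count and risks**

Total step count: 17. Longest linear sequence: 17 steps (1 → 30; 6, 17 and 18 are purchased).

The three steps most likely to fail:

Step 12 (key step). Closing the nine-membered tether ring is entropically costly. Oligomerisation, thermal [1,5]-hydrogen shift within the diene (whose ring methyl is cis to the vinyl group) or the reversible cycloaddition of the allenoate onto its own aryl ring may consume the material first. Fallback: setting out from silyl ether 15, an intermolecular Diels–Alder reaction promoted by EtAlCl2 (CH2Cl2, −20 °C) with methyl 4-methylpenta-2,3-dienoate F1 (from methyl (triphenylphosphoranylidene)acetate, 18 and Et3N via 20) should give the silyl-protected endo adduct F2. Without the tether the diene face is not controlled, so the C8a isomer would have to be separated. TBAF then cleaves the silyl ether, and the route is rejoined at 23.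

Step 14. Hydrogen-atom transfer may fail to discriminate between the ring alkene and the isopropylidene. The electron-rich phenol may be oxidised by the peroxide, or hydrogen return on the β face may give the cis-fused ring, since ring C is conformationally mobile. Fallback: setting out from 23, homogeneous hydrogenation with [Ir(cod)(PCy3)(py)]PF6 (5 mol %) under H2 (1 atm) in CH2Cl2 at 0 °C, stopped after one equivalent of hydrogen. The axial α-ester at C1 is 1,3-syn to the α face of C4a and should bind iridium and direct delivery there. This leads straight to 24 and makes no new compound.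

Step 15. Protonation of the hindered enolate may return the thermodynamically preferred axial (1α) ester or occur at the γ-carbon with conjugation of the alkene, and enolisation at C1 may be slow. Fallback: setting out from 24, the enolate is trapped (LDA, TBSCl, HMPA, −78 °C) as the isolable silyl ketene acetal aryl silyl ether F3. Protodesilylation at −78 °C with TBAF buffered by acetic acid protonates C1 from the open α face of the neutral ketene acetal and frees the phenol, rejoining the route at 26.

Further compounds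
F1 | step 12 | methyl 4-methylpenta-2,3-dienoate | COC(=O)C=C=C(C)C
F2 | step 12 | methyl (1S,5S,6S,8aS)-5-{[2-(tert-butyldimethylsilyloxy)-5-methoxy-3-methylphenyl]methyl}-5,6,8a-trimethyl-2-(propan-2-ylidene)-1,2,3,5,6,7,8,8a-octahydronaphthalene-1-carboxylate | COc1cc(C)c(O[Si](C)(C)C(C)(C)C)c(C[C@]2(C)C3=CCC(=C(C)C)[C@H](C(=O)OC)[C@]3(C)CC[C@@H]2C)c1
F0 | step 14 | none | none
F3 | step 15 | tert-butyldimethylsilyl methyl ketene acetal at C1 of 24 with the phenol as its tert-butyldimethylsilyl ether | COc1cc(C)c(O[Si](C)(C)C(C)(C)C)c(C[C@]2(C)[C@H]3CCC(=C(C)C)C(=C(OC)O[Si](C)(C)C(C)(C)C)[C@]3(C)CC[C@@H]2C)c1
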